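**Plan**

- Retrosynthesis: the C8–O ester bond is cut first (the angelate is put on with inversion), then C7–C8, which opens the ten-membered ring to a C8 aldehyde tethered to a 3-(bromomethyl)butenolide. Further cuts are C1=C10 (Wittig), C11–C12 with C12–O6 (carbonylative lactonisation), C6–C7 (acetylide acylation) and C4–C5 (auxiliary alkylation).
- Enabling feature: the α-methylene-γ-lactone O–C12(=O)–C11(=C13H2)–C7–C6 hides an allyl unit C13–C11–C7. Its γ-carbon C7 is a carbon of the cyclodecene ring and neighbours oxygen-bearing C8, so an allylmetal at C13 adding through C7 to a C8 aldehyde makes the ring bond, C7, C8 and the exocyclic methylene at once.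
- Forward order: C4 is set and stored in a butyrolactone. Acetylide opening, ynone reduction, hydroalumination–iodination and carbonylation build the butenolide (first ring). The chain is extended at C1 by Wittig olefination, bromide and aldehyde are unveiled, and the ten-membered ring (second ring) closes last, before esterification and desilylation.
- Stereochemistry: C4 from the oxazolidinone auxiliary; C6 from catalyst-controlled transfer hydrogenation; C7 from C6 during ring closure (trans lactone); C8 from the chair transition state of the ring closure (8S), then inverted to 8R in the Mitsunobu esterification. The C1=C10 geometry comes from the stabilised ylide and the Z-angelate from angelic acid itself.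

Key step: step 15

Assumption: germacrane numbering is used for all atoms (ring C1–C10, lactone carbons C11–C13 with the ring oxygen on C6, ester carbon C14, hydroxymethyl carbon C15), and the allylindium of the bromomethylbutenolide is taken to react inside the ring through the same closed chair transition state as in intermolecular additions.

**Route**

Step 1
Reactants: 1 hex-5-enoic acid; 2 (4S)-4-benzyl-1,3-oxazolidin-2-one
Product: 4 (4S)-4-benzyl-3-(hex-5-enoyl)-1,3-oxazolidin-2-one, via mixed pivalic anhydride 3 (not isolated)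
Conditions: PivCl, Et3N, THF, −20 °C; then 2, LiCl, −20 °C → rt
Reagents that add atoms: none
Why: Mixed-anhydride N-acylation of an oxazolidinone, in which the LiCl/Et3N-activated auxiliary attacks the unhindered hexenoyl carbonyl of the pivalic anhydride; no stereocentre is formed.

Step 2
Reactants: 4 (4S)-4-benzyl-3-(hex-5-enoyl)-1,3-oxazolidin-2-one; 5 tert-butyl bromoacetate
Product: 7 tert-butyl (3R)-3-{[(4S)-4-benzyl-2-oxo-1,3-oxazolidin-3-yl]carbonyl}hept-6-enoate, via sodium enolate 6 (not isolated)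
Conditions: NaN(SiMe3)2, THF, −78 °C; then 5, −78 → −40 °C
Reagents that add atoms: none
Why: Evans asymmetric alkylation, in which the chelated (Z)-enolate should be alkylated by the reactive α-bromo ester on the face away from the benzyl group, setting C4 (R) under auxiliary control.

Step 3
Reactants: 7 tert-butyl (3R)-3-{[(4S)-4-benzyl-2-oxo-1,3-oxazolidin-3-yl]carbonyl}hept-6-enoate
Product: 10 (4R)-4-(but-3-en-1-yl)oxolan-2-one, via hydroxy ester 8 (not isolated), via hydroxy acid 9 (not isolated)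
Conditions: LiBH4, THF, 0 °C → rt; then TFA, CH2Cl2, rt
Reagents that add atoms: none
Why: Reductive cleavage of the N-acyl oxazolidinone by LiBH4 leaves the tert-butyl ester intact and frees the C15 alcohol, and acid then removes the tert-butyl group and closes the γ-lactone (acid-catalysed lactonisation), C4 being non-epimerisable in both stages.

Step 4
Reactants: 10 (4R)-4-(but-3-en-1-yl)oxolan-2-one; 11 tert-butyldimethyl(prop-2-yn-1-yloxy)silane
Product: 13 (6R)-1-[(tert-butyldimethylsilyl)oxy]-6-(hydroxymethyl)dec-9-en-2-yn-4-one, via lithium acetylide 12 (not isolated)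
Conditions: 11, n-BuLi, THF, −78 °C; then 10, −78 °C; AcOH, −78 °C
Reagents that add atoms: none
Why: Acylation of a lithium acetylide by a γ-lactone, which should stop at the ketone because the tetrahedral lithium hemiketal alkoxide persists at −78 °C until the cold acid quench, so the C6–C7 bond and the free C15 hydroxyl arise in one operation.

Step 5
Reactants: 13 (6R)-1-[(tert-butyldimethylsilyl)oxy]-6-(hydroxymethyl)dec-9-en-2-yn-4-one
Product: 14 (6R)-1-[(tert-butyldimethylsilyl)oxy]-6-{[(tert-butyldiphenylsilyl)oxy]methyl}dec-9-en-2-yn-4-one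
Conditions: TBDPSCl, imidazole, CH2Cl2, 0 °C → rt
Reagents that add atoms: tert-butyl(chloro)diphenylsilane, CC(C)(C)[Si](Cl)(c1ccccc1)c1ccccc1
Why: Standard silylation of the primary alcohol, which also draws any cyclic hemiketal form to the open-chain ynone; TBDPS is chosen because it must later outlast an allylic TBS ether.

Step 6
Reactants: 14 (6R)-1-[(tert-butyldimethylsilyl)oxy]-6-{[(tert-butyldiphenylsilyl)oxy]methyl}dec-9-en-2-yn-4-one
Product: 15 (4R,6R)-1-[(tert-butyldimethylsilyl)oxy]-6-{[(tert-butyldiphenylsilyl)oxy]methyl}dec-9-en-2-yn-4-ol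
Conditions: RuCl[(R,R)-TsDPEN](p-cymene) (3 mol %), i-PrOH, rt
Reagents that add atoms: none
Why: Noyori asymmetric transfer hydrogenation of an alkynyl ketone, in which the (R,R)-configured divalent ruthenium catalyst should deliver hydride to the face that gives the (R)-propargylic alcohol at C6 under catalyst control, the remote C4 centre and the isolated alkene playing no part.

Step 7
Reactants: 15 (4R,6R)-1-[(tert-butyldimethylsilyl)oxy]-6-{[(tert-butyldiphenylsilyl)oxy]methyl}dec-9-en-2-yn-4-ol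
Product: 17 (2Z,4R,6R)-1-[(tert-butyldimethylsilyl)oxy]-6-{[(tert-butyldiphenylsilyl)oxy]methyl}-2-iododeca-2,9-dien-4-ol, via vinylalanate 16 (not isolated)
Conditions: NaAlH2(OCH2CH2OMe)2, THF, 0 °C → rt; then I2, THF, −78 → 0 °C
Reagents that add atoms: iodine, [I][I]
Why: Hydroxyl-directed trans-hydroalumination of the propargylic alcohol places aluminium on the distal alkyne carbon C11 in a five-membered chelate and hydrogen on C7, and iodinolysis with retention should give the (Z)-vinyl iodide whose iodine is cis to the C6 carbinol.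

Step 8
Reactants: 17 (2Z,4R,6R)-1-[(tert-butyldimethylsilyl)oxy]-6-{[(tert-butyldiphenylsilyl)oxy]methyl}-2-iododeca-2,9-dien-4-ol
Product: 18 (5R)-3-{[(tert-butyldimethylsilyl)oxy]methyl}-5-[(2R)-2-{[(tert-butyldiphenylsilyl)oxy]methyl}hex-5-en-1-yl]furan-2(5H)-one
Conditions: PdCl2(PPh3)2 (5 mol %), CO (1 atm), i-Pr2NEt, THF, 45 °C
Reagents that add atoms: carbon monoxide, [C-]#[O+]
Why: Palladium-catalysed carbonylative lactonisation of a (Z)-γ-hydroxy vinyl iodide, in which oxidative addition to zerovalent palladium, CO insertion and capture of the acylpalladium by the cis C6 hydroxyl close the butenolide without touching C6.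

Step 9
Reactants: 18 (5R)-3-{[(tert-butyldimethylsilyl)oxy]methyl}-5-[(2R)-2-{[(tert-butyldiphenylsilyl)oxy]methyl}hex-5-en-1-yl]furan-2(5H)-one
Product: 20 (4R)-4-{[(tert-butyldiphenylsilyl)oxy]methyl}-5-[(2R)-4-{[(tert-butyldimethylsilyl)oxy]methyl}-5-oxo-2,5-dihydrofuran-2-yl]pentanal, via diol 19 (not isolated)
Conditions: OsO4 (2 mol %), NaIO4, 2,6-lutidine, dioxane/H2O 3:1, rt
Reagents that add atoms: sodium periodate, [Na+].[O-]I(=O)(=O)=O (net oxygen source, delivered through catalytic osmium tetroxide, O=[Os](=O)(=O)=O)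
Why: Lemieux–Johnson oxidative cleavage, in which OsO4 should select the electron-rich monosubstituted alkene over the electron-poor trisubstituted butenolide alkene and periodate cleaves the glycol to the C1 aldehyde.

Step 10
Reactants: 21 methyl (triphenyl-λ5-phosphanylidene)acetate; 22 allyl bromide
Product: 24 methyl 2-(triphenyl-λ5-phosphanylidene)pent-4-enoate, via phosphonium bromide 23 (not isolated)
Conditions: CHCl3, reflux; then aq. NaOH, CH2Cl2, rt
Reagents that add atoms: none
Why: C-alkylation of a stabilised phosphorus ylide by an allylic bromide followed by deprotonation of the phosphonium salt, the usual way to α-substituted ester ylides.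

Step 11
Reactants: 20 (4R)-4-{[(tert-butyldiphenylsilyl)oxy]methyl}-5-[(2R)-4-{[(tert-butyldimethylsilyl)oxy]methyl}-5-oxo-2,5-dihydrofuran-2-yl]pentanal; 24 methyl 2-(triphenyl-λ5-phosphanylidene)pent-4-enoate
Product: 25 methyl (2E,6R)-6-{[(tert-butyldiphenylsilyl)oxy]methyl}-7-[(2R)-4-{[(tert-butyldimethylsilyl)oxy]methyl}-5-oxo-2,5-dihydrofuran-2-yl]-2-(prop-2-en-1-yl)hept-2-enoate
Conditions: toluene, 90 °C
Reagents that add atoms: none
Why: Wittig olefination with an α-substituted ester-stabilised ylide, which is too weakly basic to epimerise C6 and should give the trisubstituted enoate with C2 trans to the ester (2E, that is C2 and C9 cis as required in the ring); the allyl group carries C9 and a masked C8 aldehyde.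

Step 12
Reactants: 25 methyl (2E,6R)-6-{[(tert-butyldiphenylsilyl)oxy]methyl}-7-[(2R)-4-{[(tert-butyldimethylsilyl)oxy]methyl}-5-oxo-2,5-dihydrofuran-2-yl]-2-(prop-2-en-1-yl)hept-2-enoate
Product: 26 methyl (2E,6R)-6-{[(tert-butyldiphenylsilyl)oxy]methyl}-7-[(2R)-4-(hydroxymethyl)-5-oxo-2,5-dihydrofuran-2-yl]-2-(prop-2-en-1-yl)hept-2-enoate
Conditions: (1S)-10-camphorsulfonic acid (10 mol %), MeOH/CH2Cl2 1:1, 0 °C
Reagents that add atoms: none
Why: Acid-catalysed methanolysis cleaves the primary allylic TBS ether chemoselectively, while the far more acid-stable TBDPS ether at C15, the lactone and the methyl ester should stay untouched.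

Step 13
Reactants: 26 methyl (2E,6R)-6-{[(tert-butyldiphenylsilyl)oxy]methyl}-7-[(2R)-4-(hydroxymethyl)-5-oxo-2,5-dihydrofuran-2-yl]-2-(prop-2-en-1-yl)hept-2-enoate
Product: 27 methyl (2E,6R)-7-[(2R)-4-(bromomethyl)-5-oxo-2,5-dihydrofuran-2-yl]-6-{[(tert-butyldiphenylsilyl)oxy]methyl}-2-(prop-2-en-1-yl)hept-2-enoate
Conditions: CBr4, PPh3, CH2Cl2, 0 °C
Reagents that add atoms: carbon tetrabromide, BrC(Br)(Br)Br
Why: Appel bromination, in which bromide displaces the alkoxyphosphonium group at the primary allylic carbon C13 by SN2 under neutral conditions that leave C6 and the silyl ether alone.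

Step 14
Reactants: 27 methyl (2E,6R)-7-[(2R)-4-(bromomethyl)-5-oxo-2,5-dihydrofuran-2-yl]-6-{[(tert-butyldiphenylsilyl)oxy]methyl}-2-(prop-2-en-1-yl)hept-2-enoate
Product: 29 methyl (2E,6R)-7-[(2R)-4-(bromomethyl)-5-oxo-2,5-dihydrofuran-2-yl]-6-{[(tert-butyldiphenylsilyl)oxy]methyl}-2-(2-oxoethyl)hept-2-enoate, via diol 28 (not isolated)
Conditions: OsO4 (2 mol %), NaIO4, 2,6-lutidine, dioxane/H2O 3:1, 0 °C → rt; extracted and used crude at once
Reagents that add atoms: sodium periodate, [Na+].[O-]I(=O)(=O)=O (net oxygen source, delivered through catalytic osmium tetroxide, O=[Os](=O)(=O)=O)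
Why: Lemieux–Johnson cleavage of the only electron-rich alkene (the terminal vinyl group; the enoate and butenolide alkenes are deactivated) should release the C8 aldehyde under lutidine-buffered conditions, and the β,γ-unsaturated aldehyde is used immediately so that it has no time to move into conjugation.

Step 15
Reactants: 29 methyl (2E,6R)-7-[(2R)-4-(bromomethyl)-5-oxo-2,5-dihydrofuran-2-yl]-6-{[(tert-butyldiphenylsilyl)oxy]methyl}-2-(2-oxoethyl)hept-2-enoate
Product: 31 methyl (3aR,4S,6E,10R,11aR)-10-{[(tert-butyldiphenylsilyl)oxy]methyl}-4-hydroxy-3-methylidene-2-oxo-2,3,3a,4,5,8,9,10,11,11a-decahydrocyclodeca[b]furan-6-carboxylate, via allylindium dibromide 30 (not isolated)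
Conditions: indium powder (3 equiv), THF/H2O 3:1, rt; 29 added over 12 h to a final 2 mM
Reagents that add atoms: none
Why: Indium metal inserts into the allylic C13–Br bond and the allylindium adds through its γ-carbon C7 to the tethered C8 aldehyde via a six-membered cyclic transition state (In–O–C8–C7–C11–C13), so that C7–C8 forms while the double bond moves to the exocyclic C11=C13 position. The closest known reaction type is the zinc- or indium-mediated Barbier addition of 3-(bromomethyl)furan-2(5H)-ones to aldehydes, which gives β-(hydroxyalkyl)-α-methylene-γ-butyrolactones, run here intramolecularly at high dilution in the manner of macrocyclic Barbier and Nozaki–Hiyama closures of germacranolides. The only ring closed is the ten-membered carbocycle, by a 10-exo-trig attack of C7 on the aldehyde carbon. C7 is controlled by the C6 stereocentre: the aldehyde should be taken up on the butenolide face anti to the C5 arm, giving the trans-fused lactone. C8 is controlled by the chair form of the cyclic transition state, in which the ring-locked allyl unit (C6 trans to C13) and a C9 methylene lying anti to C11 place the aldehyde oxygen anti to C6; this is expected to give the 8S alcohol (O8 trans to C11 on the ring), the epimer of the acyloxy configuration of the target, which step 16 inverts. The step needs γ- over α-attack (secured by the cyclic transition state), ring closure over oligomerisation (slow addition, high dilution) and an intact β,γ-unsaturated aldehyde (neutral aqueous medium, aldehyde used as made).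

Step 16
Reactants: 31 methyl (3aR,4S,6E,10R,11aR)-10-{[(tert-butyldiphenylsilyl)oxy]methyl}-4-hydroxy-3-methylidene-2-oxo-2,3,3a,4,5,8,9,10,11,11a-decahydrocyclodeca[b]furan-6-carboxylate; 32 angelic acid, (2Z)-2-methylbut-2-enoic acid
Product: 34 methyl (3aS,4R,6E,10R,11aR)-10-{[(tert-butyldiphenylsilyl)oxy]methyl}-4-{[(2Z)-2-methylbut-2-enoyl]oxy}-3-methylidene-2-oxo-2,3,3a,4,5,8,9,10,11,11a-decahydrocyclodeca[b]furan-6-carboxylate, via alkoxyphosphonium angelate 33 (not isolated)
Conditions: PPh3, diisopropyl azodicarboxylate, 32, toluene, 0 °C → rt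
Reagents that add atoms: none
Why: Mitsunobu esterification, in which the C8 hydroxyl is activated as its alkoxyphosphonium ion and displaced by angelate in an SN2 reaction with inversion (8S to 8R), under neutral conditions without acyl activation so that the Z alkene of the acid should not isomerise.

Step 17
Reactants: 34 methyl (3aS,4R,6E,10R,11aR)-10-{[(tert-butyldiphenylsilyl)oxy]methyl}-4-{[(2Z)-2-methylbut-2-enoyl]oxy}-3-methylidene-2-oxo-2,3,3a,4,5,8,9,10,11,11a-decahydrocyclodeca[b]furan-6-carboxylate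
Product: 35 methyl (3aS,4R,6E,10R,11aR)-10-(hydroxymethyl)-4-{[(2Z)-2-methylbut-2-enoyl]oxy}-3-methylidene-2-oxo-2,3,3a,4,5,8,9,10,11,11a-decahydrocyclodeca[b]furan-6-carboxylate (CNP0167542.1)
Conditions: HF·pyridine, pyridine, THF, 0 °C → rt
Reagents that add atoms: none
Why: Desilylation with buffered HF·pyridine, a mildly acidic fluoride source that should cleave the primary TBDPS ether while leaving the α-methylene lactone, both esters and the Z-angelate intact.

**Compound list**

1 | hex-5-enoic acid | C=CCCCC(=O)O | starting material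
2 | (4S)-4-benzyl-1,3-oxazolidin-2-one | O=C1N[C@@H](Cc2ccccc2)CO1 | starting material
3 | hex-5-enoic pivalic anhydride | C=CCCCC(=O)OC(=O)C(C)(C)C | intermediate
4 | (4S)-4-benzyl-3-(hex-5-enoyl)-1,3-oxazolidin-2-one | C=CCCCC(=O)N1[C@@H](Cc2ccccc2)COC1=O | intermediate
5 | tert-butyl bromoacetate | CC(C)(C)OC(=O)CBr | starting material
6 | sodium (Z)-enolate of 4 | C=CCC/C=C(\[O-])N1[C@@H](Cc2ccccc2)COC1=O.[Na+] | intermediate
7 | tert-butyl (3R)-3-{[(4S)-4-benzyl-2-oxo-1,3-oxazolidin-3-yl]carbonyl}hept-6-enoate | C=CCC[C@@H](C(=O)N1[C@@H](Cc2ccccc2)COC1=O)CC(=O)OC(C)(C)C | intermediate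
8 | tert-butyl (3R)-3-(hydroxymethyl)hept-6-enoate | C=CCC[C@@H](CO)CC(=O)OC(C)(C)C | intermediate
9 | (3R)-3-(hydroxymethyl)hept-6-enoic acid | C=CCC[C@@H](CO)CC(=O)O | intermediate
10 | (4R)-4-(but-3-en-1-yl)oxolan-2-one | C=CCC[C@H]1COC(=O)C1 | intermediate
11 | tert-butyldimethyl(prop-2-yn-1-yloxy)silane | C#CCO[Si](C)(C)C(C)(C)C | starting material
12 | lithium acetylide of 11 | [Li]C#CCO[Si](C)(C)C(C)(C)C | intermediate
13 | (6R)-1-[(tert-butyldimethylsilyl)oxy]-6-(hydroxymethyl)dec-9-en-2-yn-4-one | C=CCC[C@@H](CO)CC(=O)C#CCO[Si](C)(C)C(C)(C)C | intermediate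
14 | (6R)-1-[(tert-butyldimethylsilyl)oxy]-6-{[(tert-butyldiphenylsilyl)oxy]methyl}dec-9-en-2-yn-4-one | C=CCC[C@@H](CO[Si](c1ccccc1)(c1ccccc1)C(C)(C)C)CC(=O)C#CCO[Si](C)(C)C(C)(C)C | intermediate
15 | (4R,6R)-1-[(tert-butyldimethylsilyl)oxy]-6-{[(tert-butyldiphenylsilyl)oxy]methyl}dec-9-en-2-yn-4-ol | C=CCC[C@@H](CO[Si](c1ccccc1)(c1ccccc1)C(C)(C)C)C[C@@H](O)C#CCO[Si](C)(C)C(C)(C)C | intermediate
16 | sodium bis(2-methoxyethoxy)aluminate chelate from hydroalumination of 15 (five-membered ring O–C6–C7=C11–Al, Al on C11, H on C7) | C=CCC[C@@H](CO[Si](c1ccccc1)(c1ccccc1)C(C)(C)C)C[C@H]1O[Al-](OCCOC)(OCCOC)C(CO[Si](C)(C)C(C)(C)C)=C1.[Na+] | intermediate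
17 | (2Z,4R,6R)-1-[(tert-butyldimethylsilyl)oxy]-6-{[(tert-butyldiphenylsilyl)oxy]methyl}-2-iododeca-2,9-dien-4-ol | C=CCC[C@@H](CO[Si](c1ccccc1)(c1ccccc1)C(C)(C)C)C[C@@H](O)/C=C(\I)CO[Si](C)(C)C(C)(C)C | intermediate
18 | (5R)-3-{[(tert-butyldimethylsilyl)oxy]methyl}-5-[(2R)-2-{[(tert-butyldiphenylsilyl)oxy]methyl}hex-5-en-1-yl]furan-2(5H)-one | C=CCC[C@@H](CO[Si](c1ccccc1)(c1ccccc1)C(C)(C)C)C[C@H]1OC(=O)C(CO[Si](C)(C)C(C)(C)C)=C1 | intermediate
19 | (5R)-3-{[(tert-butyldimethylsilyl)oxy]methyl}-5-[(2R)-2-{[(tert-butyldiphenylsilyl)oxy]methyl}-5,6-dihydroxyhexyl]furan-2(5H)-one (both epimers at the new carbinol) | OCC(O)CC[C@@H](CO[Si](c1ccccc1)(c1ccccc1)C(C)(C)C)C[C@H]1OC(=O)C(CO[Si](C)(C)C(C)(C)C)=C1 | intermediate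
20 | (4R)-4-{[(tert-butyldiphenylsilyl)oxy]methyl}-5-[(2R)-4-{[(tert-butyldimethylsilyl)oxy]methyl}-5-oxo-2,5-dihydrofuran-2-yl]pentanal | O=CCC[C@@H](CO[Si](c1ccccc1)(c1ccccc1)C(C)(C)C)C[C@H]1OC(=O)C(CO[Si](C)(C)C(C)(C)C)=C1 | intermediate
21 | methyl (triphenyl-λ5-phosphanylidene)acetate | COC(=O)C=P(c1ccccc1)(c1ccccc1)c1ccccc1 | starting material
22 | allyl bromide (3-bromoprop-1-ene) | C=CCBr | starting material
23 | (1-methoxy-1-oxopent-4-en-2-yl)triphenylphosphonium bromide | COC(=O)C(CC=C)[P+](c1ccccc1)(c1ccccc1)c1ccccc1.[Br-] | intermediate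
24 | methyl 2-(triphenyl-λ5-phosphanylidene)pent-4-enoate | COC(=O)C(CC=C)=P(c1ccccc1)(c1ccccc1)c1ccccc1 | intermediate
25 | methyl (2E,6R)-6-{[(tert-butyldiphenylsilyl)oxy]methyl}-7-[(2R)-4-{[(tert-butyldimethylsilyl)oxy]methyl}-5-oxo-2,5-dihydrofuran-2-yl]-2-(prop-2-en-1-yl)hept-2-enoate | C=CC/C(C(=O)OC)=C\CC[C@@H](CO[Si](c1ccccc1)(c1ccccc1)C(C)(C)C)C[C@H]1OC(=O)C(CO[Si](C)(C)C(C)(C)C)=C1 | intermediate
26 | methyl (2E,6R)-6-{[(tert-butyldiphenylsilyl)oxy]methyl}-7-[(2R)-4-(hydroxymethyl)-5-oxo-2,5-dihydrofuran-2-yl]-2-(prop-2-en-1-yl)hept-2-enoate | C=CC/C(C(=O)OC)=C\CC[C@@H](CO[Si](c1ccccc1)(c1ccccc1)C(C)(C)C)C[C@H]1OC(=O)C(CO)=C1 | intermediate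
27 | methyl (2E,6R)-7-[(2R)-4-(bromomethyl)-5-oxo-2,5-dihydrofuran-2-yl]-6-{[(tert-butyldiphenylsilyl)oxy]methyl}-2-(prop-2-en-1-yl)hept-2-enoate | C=CC/C(C(=O)OC)=C\CC[C@@H](CO[Si](c1ccccc1)(c1ccccc1)C(C)(C)C)C[C@H]1OC(=O)C(CBr)=C1 | intermediate
28 | methyl (2E,6R)-7-[(2R)-4-(bromomethyl)-5-oxo-2,5-dihydrofuran-2-yl]-6-{[(tert-butyldiphenylsilyl)oxy]methyl}-2-(2,3-dihydroxypropyl)hept-2-enoate (both epimers at the new carbinol) | OCC(O)C/C(C(=O)OC)=C\CC[C@@H](CO[Si](c1ccccc1)(c1ccccc1)C(C)(C)C)C[C@H]1OC(=O)C(CBr)=C1 | intermediate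
29 | methyl (2E,6R)-7-[(2R)-4-(bromomethyl)-5-oxo-2,5-dihydrofuran-2-yl]-6-{[(tert-butyldiphenylsilyl)oxy]methyl}-2-(2-oxoethyl)hept-2-enoate (C8 aldehyde, key-step precursor) | O=CC/C(C(=O)OC)=C\CC[C@@H](CO[Si](c1ccccc1)(c1ccccc1)C(C)(C)C)C[C@H]1OC(=O)C(CBr)=C1 | intermediate
30 | allylindium dibromide of 29 (trivalent indium on C13 in place of bromine) | O=CC/C(C(=O)OC)=C\CC[C@@H](CO[Si](c1ccccc1)(c1ccccc1)C(C)(C)C)C[C@H]1OC(=O)C(C[In](Br)Br)=C1 | intermediate
31 | methyl (3aR,4S,6E,10R,11aR)-10-{[(tert-butyldiphenylsilyl)oxy]methyl}-4-hydroxy-3-methylidene-2-oxo-2,3,3a,4,5,8,9,10,11,11a-decahydrocyclodeca[b]furan-6-carboxylate (8S alcohol, trans lactone) | C=C1C(=O)O[C@@H]2C[C@H](CO[Si](c3ccccc3)(c3ccccc3)C(C)(C)C)CC/C=C(/C(=O)OC)C[C@H](O)[C@@H]12 | intermediate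
32 | angelic acid, (2Z)-2-methylbut-2-enoic acid | C/C=C(/C)C(=O)O | starting material
33 | C8-O-triphenylphosphonium derivative of 31 with angelate counter-ion | C=C1C(=O)O[C@@H]2C[C@H](CO[Si](c3ccccc3)(c3ccccc3)C(C)(C)C)CC/C=C(/C(=O)OC)C[C@H](O[P+](c3ccccc3)(c3ccccc3)c3ccccc3)[C@@H]12.C/C=C(/C)C(=O)[O-] | intermediate
34 | methyl (3aS,4R,6E,10R,11aR)-10-{[(tert-butyldiphenylsilyl)oxy]methyl}-4-{[(2Z)-2-methylbut-2-enoyl]oxy}-3-methylidene-2-oxo-2,3,3a,4,5,8,9,10,11,11a-decahydrocyclodeca[b]furan-6-carboxylate | C=C1C(=O)O[C@@H]2C[C@H](CO[Si](c3ccccc3)(c3ccccc3)C(C)(C)C)CC/C=C(/C(=O)OC)C[C@@H](OC(=O)/C(C)=C\C)[C@@H]12 | intermediate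
35 | methyl (3aS,4R,6E,10R,11aR)-10-(hydroxymethyl)-4-{[(2Z)-2-methylbut-2-enoyl]oxy}-3-methylidene-2-oxo-2,3,3a,4,5,8,9,10,11,11a-decahydrocyclodeca[b]furan-6-carboxylate | C=C1C(=O)O[C@@H]2C[C@H](CO)CC/C=C(/C(=O)OC)C[C@@H](OC(=O)/C(C)=C\C)[C@@H]12 | target

**Step count and risks**

Total step count: 17. Longest linear sequence: 16 steps (steps 1–9 and 11–17; step 10 prepares the ylide).

Step 15 (ring closure). What may go wrong: once the tether is in place, facial selection at the aldehyde carbon may not follow the chair model, so that C8 forms as a mixture or mainly as the other epimer. Fallback: setting out from 29, the ring closure is run as described and the 8R alcohol, methyl (3aR,4R,6E,10R,11aR)-10-{[(tert-butyldiphenylsilyl)oxy]methyl}-4-hydroxy-3-methylidene-2-oxo-2,3,3a,4,5,8,9,10,11,11a-decahydrocyclodeca[b]furan-6-carboxylate F1, is not inverted but acylated with retention. For this, 32 is converted with 2,4,6-trichlorobenzoyl chloride and Et3N in toluene into (2Z)-2-methylbut-2-enoic 2,4,6-trichlorobenzoic anhydride F2, which should esterify F1 at 80 °C without DMAP (Yamaguchi-type acylation). This comes back to the route at 34, so both C8 epimers are usable.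

Step 16 (Mitsunobu esterification). What may go wrong: the alkoxyphosphonium ion at the hindered ring carbon C8 may eliminate toward C7 or C9, or resist displacement. Fallback: setting out from 31, the alcohol is converted with chloromethanesulfonyl chloride and pyridine (CH2Cl2, 0 °C) into the C8 chloromethanesulfonate of 31 F3. This is displaced with inversion by cesium (2Z)-2-methylbut-2-enoate F4 (made from 32 and Cs2CO3) with 18-crown-6 in toluene at 50 °C, a sulfonate-displacement protocol used for hindered secondary alcohols. It comes back to the route at 34.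

Step 14 (release of the C8 aldehyde). What may go wrong: migration of the β,γ-double bond into conjugation with the aldehyde in the buffered aqueous medium, competing osmylation of the two electron-poor alkenes, or solvolysis of the allylic bromide. Fallback: C8 is carried as a protected primary alcohol and oxidised at the end, setting out from 20 and 21.
- 21 is alkylated with 1-(2-iodoethoxymethyl)-4-methoxybenzene to {1-methoxy-4-[(4-methoxybenzyl)oxy]-1-oxobutan-2-yl}triphenylphosphonium iodide F5, and aqueous NaOH gives methyl 4-[(4-methoxybenzyl)oxy]-2-(triphenyl-λ5-phosphanylidene)butanoate F6.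
- Wittig reaction of F6 with 20 (toluene, 90 °C) should give methyl (2E,6R)-6-{[(tert-butyldiphenylsilyl)oxy]methyl}-7-[(2R)-4-{[(tert-butyldimethylsilyl)oxy]methyl}-5-oxo-2,5-dihydrofuran-2-yl]-2-{2-[(4-methoxybenzyl)oxy]ethyl}hept-2-enoate F7.
- Camphorsulfonic acid in methanol removes the TBS group to give the 4-(hydroxymethyl)furanone analogue of F7 F8, and CBr4/PPh3 converts it into the 4-(bromomethyl)furanone analogue of F7 F9.
- DDQ in CH2Cl2/pH 7 buffer removes the 4-methoxybenzyl group to give methyl (2E,6R)-7-[(2R)-4-(bromomethyl)-5-oxo-2,5-dihydrofuran-2-yl]-6-{[(tert-butyldiphenylsilyl)oxy]methyl}-2-(2-hydroxyethyl)hept-2-enoate F10.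
- F10 is oxidised without delay with Dess–Martin periodinane and NaHCO3 in CH2Cl2 at 0 °C, which comes back to the route at 29.

Further compounds
F1 | step 15 | methyl (3aR,4R,6E,10R,11aR)-10-{[(tert-butyldiphenylsilyl)oxy]methyl}-4-hydroxy-3-methylidene-2-oxo-2,3,3a,4,5,8,9,10,11,11a-decahydrocyclodeca[b]furan-6-carboxylate (8R alcohol) | C=C1C(=O)O[C@@H]2C[C@H](CO[Si](c3ccccc3)(c3ccccc3)C(C)(C)C)CC/C=C(/C(=O)OC)C[C@@H](O)[C@@H]12
F2 | step 15 | (2Z)-2-methylbut-2-enoic 2,4,6-trichlorobenzoic anhydride | C/C=C(/C)C(=O)OC(=O)c1c(Cl)cc(Cl)cc1Cl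
F3 | step 16 | C8 chloromethanesulfonate of 31 | C=C1C(=O)O[C@@H]2C[C@H](CO[Si](c3ccccc3)(c3ccccc3)C(C)(C)C)CC/C=C(/C(=O)OC)C[C@H](OS(=O)(=O)CCl)[C@@H]12
F4 | step 16 | cesium (2Z)-2-methylbut-2-enoate | C/C=C(/C)C(=O)[O-].[Cs+]
F5 | step 14 | {1-methoxy-4-[(4-methoxybenzyl)oxy]-1-oxobutan-2-yl}triphenylphosphonium iodide | COC(=O)C(CCOCc1ccc(OC)cc1)[P+](c1ccccc1)(c1ccccc1)c1ccccc1.[I-]
F6 | step 14 | methyl 4-[(4-methoxybenzyl)oxy]-2-(triphenyl-λ5-phosphanylidene)butanoate | COC(=O)C(CCOCc1ccc(OC)cc1)=P(c1ccccc1)(c1ccccc1)c1ccccc1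
F7 | step 14 | methyl (2E,6R)-6-{[(tert-butyldiphenylsilyl)oxy]methyl}-7-[(2R)-4-{[(tert-butyldimethylsilyl)oxy]methyl}-5-oxo-2,5-dihydrofuran-2-yl]-2-{2-[(4-methoxybenzyl)oxy]ethyl}hept-2-enoate | COc1ccc(COCC/C(C(=O)OC)=C\CC[C@@H](CO[Si](c2ccccc2)(c2ccccc2)C(C)(C)C)C[C@H]2OC(=O)C(CO[Si](C)(C)C(C)(C)C)=C2)cc1
F8 | step 14 | methyl (2E,6R)-6-{[(tert-butyldiphenylsilyl)oxy]methyl}-7-[(2R)-4-(hydroxymethyl)-5-oxo-2,5-dihydrofuran-2-yl]-2-{2-[(4-methoxybenzyl)oxy]ethyl}hept-2-enoate | COc1ccc(COCC/C(C(=O)OC)=C\CC[C@@H](CO[Si](c2ccccc2)(c2ccccc2)C(C)(C)C)C[C@H]2OC(=O)C(CO)=C2)cc1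
F9 | step 14 | methyl (2E,6R)-7-[(2R)-4-(bromomethyl)-5-oxo-2,5-dihydrofuran-2-yl]-6-{[(tert-butyldiphenylsilyl)oxy]methyl}-2-{2-[(4-methoxybenzyl)oxy]ethyl}hept-2-enoate | COc1ccc(COCC/C(C(=O)OC)=C\CC[C@@H](CO[Si](c2ccccc2)(c2ccccc2)C(C)(C)C)C[C@H]2OC(=O)C(CBr)=C2)cc1
F10 | step 14 | methyl (2E,6R)-7-[(2R)-4-(bromomethyl)-5-oxo-2,5-dihydrofuran-2-yl]-6-{[(tert-butyldiphenylsilyl)oxy]methyl}-2-(2-hydroxyethyl)hept-2-enoate | OCC/C(C(=O)OC)=C\CC[C@@H](CO[Si](c1ccccc1)(c1ccccc1)C(C)(C)C)C[C@H]1OC(=O)C(CBr)=C1
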